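all flasks: starting material 0.012 M
- dawn: second substrate 0.030 M; free enzyme 0.86 µM; run made earlier
- spring: second substrate 0.030 M; free enzyme 0.98 µM; run made earlier
- dusk: second substrate 0.030 M; free enzyme 1 µM; run made earlier
- red: second substrate 0.0300 M; free enzyme 0.80 µM; time 8.0 min
- teal: second substrate 0.0300 M; free enzyme 1.2 µM; time 8.0 min

| dawn: time / min | dawn: target / % | spring: time / min | spring: target / % | dusk: time / min | dusk: target / % |
|---|---|---|---|---|---|
| 1.50 | 16.6 | 0.667 | 9.4 | 0.667 | 8.2 |
| 3.00 | 28.4 | 2.00 | 23.4 | 1.33 | 16.6 |
| 5.00 | 43.4 | 4.00 | 41.5 | 2.50 | 30.1 |
| 6.00 | 49.8 | 6.00 | 54.0 | 4.00 | 42.2 |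
| 8.00 | 58.0 | 8.00 | 63.5 | 8.00 | 64.2 |

(standard deviation of a reading: 0.5 percentage points)

- the winner by amount of target, in percent of the starting material charged; "neither" if no more than 2 percentage points parts them (red / teal / neither)
- how much target is there at the end, in percent of the starting material charged: red
- how much target is there at the end, in percent of the starting material charged: teal

- the analysis behind the earlier runs scatters by 0.5 percentage points, standard deviation

Start from 7700: that many molecules of target per enzyme charged stood in the dusk run at 8.00 min. Call this count N = c(target)/c(free enzyme charged), a turnover number. If N were the same in every run, you would get a yield by multiplying N by the enzyme charge and dividing by 0.012 M.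

But dusk's N on dawn's 0.86 µM gives 55.2%, while dawn read 58.0%, a gap well outside the scatter of 0.5 percentage points. So N shifts with the enzyme charge: dawn's N is 8090, higher than dusk's.

Spring, with an enzyme charge between theirs, gives 7780, below dawn's and above dusk's, so a straight line through dawn and dusk is fair. My own reckoning extends that line, although both new charges lie outside the runs. Red gets N = 8260, hence 55.1%. Teal gets N = 7150, hence 71.5%. They stand 16 points apart, against a margin of 2 points, so my winner is teal.

The forecast says teal, with red at 55.5% and teal at 70.5%, 1.00 point under my teal: “Teal clearly wins”.

The flask gives teal, with red at 55.4% and teal at 73.7%.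

    starting material + free enzyme ⇌ first complex (K = 53.0 /M, k = 51000 /M/s)
    first complex → loaded enzyme + first product (k = 93.0 /s)
    second substrate + loaded enzyme ⇌ second complex (K = 62.0 /M, k = 66000 /M/s)
    second complex → free enzyme + target (k = 270 /s)
    second complex → spent catalyst (k = 0.0130 /s)

In counts, red's N is 8300 and teal's is 7370, below dusk's 7700. Neither flask has stopped at 8.00 min: starting material stands at 44.6% in red and 26.3% in teal. Now read the red flask early, at 2.0 min. Spring's N at 2.00 min is 2870, which on red's enzyme charge gives 19.1%. That neighbour holds 19.6%, an N of 2950.

The data are calculated on assumed constants, and the scatter is random.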